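Ring B is opened at its ketone: C1 is removed as carbon monoxide, so that C1–C2 and C1–C8a are made in one operation. The feature exploited is that the C1 carbonyl lies between the C2 methylene and C8a, the only unsubstituted ring-A carbon ortho to the C4a side chain (C5 holds the pyrone) and activated by the C8 oxygen. A palladium/light carbonylation of a primary iodide therefore closes ring B on an arene that already carries the pyrone, the isopentyl chain and the (R)-carbinol derived from (R)-epichlorohydrin. The precursor is the aryl pyrone with a (2R)-2-silyloxy-3-iodopropyl chain; phenol and pyrone hydroxyl are methoxymethyl ethers, so one mild acid step finishes the synthesis.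

Key step: step 10

Assumption: 1-tetralone numbering is used (C1 ketone, C3 carbinol, C5 pyrone-bearing carbon, C8 phenol carbon); the single stereocentre of the target is (3R); 3,5-dibromophenol is taken as the commercial arene.

Remark: a 3-oxygenated 1-tetralone loses its C3 substituent easily (aromatisation to a naphthol). The C8 oxygen therefore travels as a methoxymethyl ether (no Lewis-acid demethylation at the end), and the carbonylation uses a weak, water-free amine base.

Step 1
Reactants: 1 3,5-dibromophenol
Product: 2 1,3-dibromo-5-(methoxymethoxy)benzene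
Conditions: MOMCl, i-Pr2NEt, CH2Cl2, 0 °C → rt
Reagents that add atoms: chloromethyl methyl ether, COCCl
Why: O-alkylation of the phenol with chloromethyl methyl ether (acetal protection) gives an ether that survives the organometallic, cross-coupling and radical steps and falls in the same final acid treatment as the other two masks.

Step 2
Reactants: 2 1,3-dibromo-5-(methoxymethoxy)benzene; 3 (R)-epichlorohydrin
Product: 5 (2R)-1-[3-bromo-5-(methoxymethoxy)phenyl]-3-chloropropan-2-ol, via arylmagnesium chloride 4 (not isolated)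
Conditions: i-PrMgCl·LiCl (1.05 equiv), THF, −15 → 0 °C; CuI (10 mol %), then 3, −30 → 0 °C; aq NH4Cl
Reagents that add atoms: (R)-epichlorohydrin 3, ClC[C@H]1CO1
Why: Bromine–magnesium exchange on the doubly activated dibromide stops at the mono-Grignard reagent, and its copper-catalysed SN2 opening of the epoxide at the unsubstituted carbon leaves the C–O bond of the stereocentre untouched, so the (R) configuration of 3 is carried over unchanged into the (R)-chlorohydrin.

Step 3
Reactants: 5 (2R)-1-[3-bromo-5-(methoxymethoxy)phenyl]-3-chloropropan-2-ol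
Product: 6 tert-butyl{[(2R)-1-[3-bromo-5-(methoxymethoxy)phenyl]-3-chloropropan-2-yl]oxy}dimethylsilane
Conditions: TBSCl, imidazole, DMF, rt
Reagents that add atoms: tert-butyldimethylsilyl chloride, CC(C)(C)[Si](C)(C)Cl
Why: Imidazole-promoted silylation of the secondary alcohol is routine and prevents epoxide formation from the halohydrin in every later basic step.

Step 4
Reactants: 6 silyl-protected bromo chlorohydrin; 7 1-bromo-3-methylbutane
Product: 9 tert-butyl{[(2R)-1-chloro-3-[3-(methoxymethoxy)-5-(3-methylbutyl)phenyl]propan-2-yl]oxy}dimethylsilane, via (3-methylbutyl)zinc bromide 8 (not isolated)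
Conditions: 7, Zn dust, LiCl, THF, 50 °C; then 6, Pd(dppf)Cl2 (3 mol %), THF, 60 °C
Reagents that add atoms: 1-bromo-3-methylbutane 7 (as its zinc reagent 8), CC(C)CCBr
Why: Negishi sp2–sp3 coupling of an aryl bromide with a primary alkylzinc halide under Pd(dppf)Cl2 outruns β-hydride elimination and leaves the unactivated primary chloride and both ethers untouched.

Step 5
Reactants: 9 isopentyl arene
Product: 10 {[(2R)-1-[2-bromo-5-(methoxymethoxy)-3-(3-methylbutyl)phenyl]-3-chloropropan-2-yl]oxy}(tert-butyl)dimethylsilane
Conditions: NBS (1.05 equiv), MeCN, 0 °C → rt, dark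
Reagents that add atoms: N-bromosuccinimide, O=C1CCC(=O)N1Br
Why: Electrophilic aromatic bromination with NBS in acetonitrile goes to the position para to the alkoxy group of a 3,5-dialkyl aryl ether, which is the future C5, while ionic conditions in the dark spare the benzylic positions.

Step 6
Reactants: 11 malonyl dichloride (two molecules)
Product: 13 6-chloro-4-hydroxy-2H-pyran-2-one, via 6-chloro-4-hydroxy-2-oxo-2H-pyran-3-carbonyl chloride 12 (not isolated)
Conditions: neat, 50 °C (−HCl); then H2O (1 equiv), 1,4-dioxane, 60 °C (−CO2)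
Reagents that add atoms: none
Why: Self-condensation of malonyl dichloride (C-acylation of one molecule by a second, then ring closure through the enol oxygen of the remaining acid chloride) gives the chloropyrone acid chloride, and its hydrolysis to the vinylogous β-keto acid is followed by ready decarboxylation.

Step 7
Reactants: 13 6-chloro-4-hydroxy-2H-pyran-2-one
Product: 14 6-chloro-4-(methoxymethoxy)-2H-pyran-2-one
Conditions: MOMCl, i-Pr2NEt, CH2Cl2, 0 °C
Reagents that add atoms: chloromethyl methyl ether, COCCl
Why: O-alkylation of the acidic 4-hydroxy-2-pyrone with a hard electrophile under a hindered amine base takes place at the C4 oxygen and keeps the C6 chloride for the coupling.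

Step 8
Reactants: 10 aryl bromide; 14 6-chloro-4-(methoxymethoxy)-2H-pyran-2-one
Product: 17 6-{2-[(2R)-2-(tert-butyldimethylsilyloxy)-3-chloropropyl]-4-(methoxymethoxy)-6-(3-methylbutyl)phenyl}-4-(methoxymethoxy)-2H-pyran-2-one, via aryllithium 15 (not isolated), via arylzinc chloride 16 (not isolated)
Conditions: t-BuLi (2.0 equiv), THF, −78 °C; ZnCl2, −78 °C → rt; then 14, Pd2(dba)3 (2.5 mol %), SPhos (10 mol %), THF, 50 °C
Reagents that add atoms: 6-chloro-4-(methoxymethoxy)-2H-pyran-2-one 14, COCOc1cc(Cl)oc(=O)c1
Why: Bromine–lithium exchange at −78 °C is far faster than attack on the primary chloride, transmetalation gives an arylzinc that tolerates the lactone, and Negishi coupling with an SPhos-ligated palladium catalyst joins di-ortho-substituted arylzincs to an activated vinylic chloride such as C6–Cl of a 2-pyrone without aqueous base.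

Step 9
Reactants: 17 chloride
Product: 18 6-{2-[(2R)-2-(tert-butyldimethylsilyloxy)-3-iodopropyl]-4-(methoxymethoxy)-6-(3-methylbutyl)phenyl}-4-(methoxymethoxy)-2H-pyran-2-one
Conditions: NaI (10 equiv), butan-2-one, 80 °C, dark
Reagents that add atoms: sodium iodide, [Na+].[I-]
Why: Finkelstein halide exchange (SN2 at the primary carbon, driven by precipitation of NaCl) gives the iodide without touching the neighbouring silyloxy stereocentre.

Step 10
Reactants: 18 iodide; 19 carbon monoxide
Product: 20 (3R)-3-(tert-butyldimethylsilyloxy)-8-(methoxymethoxy)-5-[4-(methoxymethoxy)-2-oxo-2H-pyran-6-yl]-6-(3-methylbutyl)-3,4-dihydronaphthalen-1(2H)-one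
Conditions: CO (45 atm), Pd(PPh3)4 (10 mol %), 2,6-lutidine (2 equiv), benzene, 450 nm LEDs, 25 °C
Reagents that add atoms: carbon monoxide 19, [C-]#[O+]
Why: Proposed new method: photoexcited zerovalent palladium transfers one electron to the C2–I bond to give a primary radical and monovalent palladium iodide, the radical captures CO, and the resulting C1 acyl radical either adds to C8a (rearomatisation by oxidation with the monovalent palladium iodide and proton loss to lutidine) or is parked reversibly as the acylpalladium iodide or acyl iodide, an electrophile that acylates the same carbon, so both paths give the tetralone and no external nucleophile competes. The closest known reaction types are the palladium/light atom-transfer carbonylation of alkyl iodides, palladium-catalysed ring-forming C–H alkylation of arenes with alkyl iodides and acyl-radical cyclisation onto arenes to give 1-tetralones, and only their union in one operation is untested. Ring B closes as a six-membered ring by attack of the C1 acyl centre on the ortho carbon C8a (6-exo with respect to the C8a–C8 bond), after C1–C2 has been made by CO capture. No stereocentre is formed, and C3, which lies β to the radical and never carries a metal, keeps its (R) configuration and its silyloxy group. The step needs CO capture to outrun β-hydride loss, five-membered attack of the C2 radical on C8a and addition of that radical to C6 of the pyrone, which 45 atm of CO, the fully substituted and twisted-away pyrone carbon and the electron-rich 4-alkoxy-pyrone should secure, and it needs acylation at C8a alone, which is guaranteed because C5 is occupied and C8a is ortho to the C8 oxygen and para to the isopentyl group. 2,6-Lutidine binds the hydrogen iodide without releasing water or enolising the β-silyloxy ketone, and visible light leaves the pyrone chromophore unexcited.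

Step 11
Reactants: 20 protected tetralone
Product: 21 (3R)-3,8-dihydroxy-5-(4-hydroxy-2-oxo-2H-pyran-6-yl)-6-(3-methylbutyl)-3,4-dihydronaphthalen-1(2H)-one
Conditions: HCl (1.25 M in MeOH), 0 °C → rt
Reagents that add atoms: none
Why: Acid-catalysed methanolysis cleaves both methoxymethyl acetals and the secondary silyl ether in one operation at a temperature low enough to keep the β-hydroxy ketone from dehydrating, and no bond to C3 is broken, so the (R) configuration is retained.

Compound list
1 | 3,5-dibromophenol | Oc1cc(Br)cc(Br)c1 | starting material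
2 | 1,3-dibromo-5-(methoxymethoxy)benzene | COCOc1cc(Br)cc(Br)c1 | intermediate
3 | (R)-epichlorohydrin | ClC[C@H]1CO1 | starting material
4 | [3-bromo-5-(methoxymethoxy)phenyl]magnesium chloride | COCOc1cc(Br)cc([Mg]Cl)c1 | intermediate
5 | (2R)-1-[3-bromo-5-(methoxymethoxy)phenyl]-3-chloropropan-2-ol | COCOc1cc(Br)cc(C[C@@H](O)CCl)c1 | intermediate
6 | tert-butyl{[(2R)-1-[3-bromo-5-(methoxymethoxy)phenyl]-3-chloropropan-2-yl]oxy}dimethylsilane | COCOc1cc(Br)cc(C[C@@H](O[Si](C)(C)C(C)(C)C)CCl)c1 | intermediate
7 | 1-bromo-3-methylbutane | CC(C)CCBr | starting material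
8 | (3-methylbutyl)zinc bromide | CC(C)CC[Zn]Br | intermediate
9 | tert-butyl{[(2R)-1-chloro-3-[3-(methoxymethoxy)-5-(3-methylbutyl)phenyl]propan-2-yl]oxy}dimethylsilane | COCOc1cc(CCC(C)C)cc(C[C@@H](O[Si](C)(C)C(C)(C)C)CCl)c1 | intermediate
10 | {[(2R)-1-[2-bromo-5-(methoxymethoxy)-3-(3-methylbutyl)phenyl]-3-chloropropan-2-yl]oxy}(tert-butyl)dimethylsilane | COCOc1cc(CCC(C)C)c(Br)c(C[C@@H](O[Si](C)(C)C(C)(C)C)CCl)c1 | intermediate
11 | malonyl dichloride | O=C(Cl)CC(=O)Cl | starting material
12 | 6-chloro-4-hydroxy-2-oxo-2H-pyran-3-carbonyl chloride | O=C(Cl)c1c(O)cc(Cl)oc1=O | intermediate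
13 | 6-chloro-4-hydroxy-2H-pyran-2-one | O=c1cc(O)cc(Cl)o1 | intermediate
14 | 6-chloro-4-(methoxymethoxy)-2H-pyran-2-one | COCOc1cc(Cl)oc(=O)c1 | intermediate
15 | {2-[(2R)-2-(tert-butyldimethylsilyloxy)-3-chloropropyl]-4-(methoxymethoxy)-6-(3-methylbutyl)phenyl}lithium | COCOc1cc(CCC(C)C)c([Li])c(C[C@@H](O[Si](C)(C)C(C)(C)C)CCl)c1 | intermediate
16 | {2-[(2R)-2-(tert-butyldimethylsilyloxy)-3-chloropropyl]-4-(methoxymethoxy)-6-(3-methylbutyl)phenyl}zinc chloride | COCOc1cc(CCC(C)C)c([Zn]Cl)c(C[C@@H](O[Si](C)(C)C(C)(C)C)CCl)c1 | intermediate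
17 | 6-{2-[(2R)-2-(tert-butyldimethylsilyloxy)-3-chloropropyl]-4-(methoxymethoxy)-6-(3-methylbutyl)phenyl}-4-(methoxymethoxy)-2H-pyran-2-one | COCOc1cc(CCC(C)C)c(-c2cc(OCOC)cc(=O)o2)c(C[C@@H](O[Si](C)(C)C(C)(C)C)CCl)c1 | intermediate
18 | 6-{2-[(2R)-2-(tert-butyldimethylsilyloxy)-3-iodopropyl]-4-(methoxymethoxy)-6-(3-methylbutyl)phenyl}-4-(methoxymethoxy)-2H-pyran-2-one | COCOc1cc(CCC(C)C)c(-c2cc(OCOC)cc(=O)o2)c(C[C@@H](O[Si](C)(C)C(C)(C)C)CI)c1 | intermediate
19 | carbon monoxide | [C-]#[O+] | starting material
20 | (3R)-3-(tert-butyldimethylsilyloxy)-8-(methoxymethoxy)-5-[4-(methoxymethoxy)-2-oxo-2H-pyran-6-yl]-6-(3-methylbutyl)-3,4-dihydronaphthalen-1(2H)-one | CC(C)CCc1cc(OCOC)c2c(c1-c1cc(OCOC)cc(=O)o1)C[C@@H](O[Si](C)(C)C(C)(C)C)CC2=O | intermediate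
21 | (3R)-3,8-dihydroxy-5-(4-hydroxy-2-oxo-2H-pyran-6-yl)-6-(3-methylbutyl)-3,4-dihydronaphthalen-1(2H)-one | CC(C)CCc1cc(O)c2c(c1-c1cc(O)cc(=O)o1)C[C@@H](O)CC2=O | target

Total step count: 11. Longest linear sequence: 9 steps (steps 1, 2, 3, 4, 5, 8, 9, 10, 11).

Steps most likely to fail

Step 10. The acyl intermediate may fail to close onto C8a (reduction, or return to the iodide), or the C2 radical may be diverted by addition to the pyrone or by β-hydride loss before it captures CO. The fallback uses known chemistry and separates CO capture from arene acylation. It sets out from 18: light-driven palladium atom-transfer carbonylation of the alkyl iodide with water as the nucleophile (CO 45 atm, Pd(PPh3)4, 450 nm, K2CO3, benzene/H2O) should give (3R)-3-(tert-butyldimethylsilyloxy)-4-{5-(methoxymethoxy)-2-[4-(methoxymethoxy)-2-oxo-2H-pyran-6-yl]-3-(3-methylbutyl)phenyl}butanoic acid F1. 1-Chloro-N,N,2-trimethylpropenylamine in CH2Cl2 converts it under neutral conditions into (3R)-3-(tert-butyldimethylsilyloxy)-4-{5-(methoxymethoxy)-2-[4-(methoxymethoxy)-2-oxo-2H-pyran-6-yl]-3-(3-methylbutyl)phenyl}butanoyl chloride F2. Intramolecular Friedel–Crafts acylation of F2 in hexafluoroisopropanol at room temperature (no Lewis acid, suited to alkoxy-activated arenes) closes ring B at C8a and rejoins the route at 20.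

Step 8. Transmetalation and reductive elimination at the di-ortho-substituted arylzinc may be slow, so that the chloropyrone is consumed by reduction or homocoupling; the supply of 14 from step 6 may also prove erratic. The fallback builds the pyrone on the ring and needs neither 14 nor a cross-coupling. It sets out from 10: bromine–lithium exchange (t-BuLi, THF, −78 °C) and a CO2 quench give 2-[(2R)-2-(tert-butyldimethylsilyloxy)-3-chloropropyl]-4-(methoxymethoxy)-6-(3-methylbutyl)benzoic acid F3. 1-Chloro-N,N,2-trimethylpropenylamine gives 2-[(2R)-2-(tert-butyldimethylsilyloxy)-3-chloropropyl]-4-(methoxymethoxy)-6-(3-methylbutyl)benzoyl chloride F4. F4 acylates the lithium dienolate of commercial 2,2,6-trimethyl-4H-1,3-dioxin-4-one (LiHMDS, THF, −78 °C) at its γ-carbon to give 6-(2-{2-[(2R)-2-(tert-butyldimethylsilyloxy)-3-chloropropyl]-4-(methoxymethoxy)-6-(3-methylbutyl)phenyl}-2-oxoethyl)-2,2-dimethyl-4H-1,3-dioxin-4-one F5. Heating F5 in toluene at 110 °C expels acetone, and the acylketene lactonises onto the enol oxygen of the aryl ketone to give 6-{2-[(2R)-2-(tert-butyldimethylsilyloxy)-3-chloropropyl]-4-(methoxymethoxy)-6-(3-methylbutyl)phenyl}-4-hydroxy-2H-pyran-2-one F6. MOMCl/i-Pr2NEt then returns to the route at 17.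

Step 11. Acid-catalysed loss of water at C3 with aromatisation of ring B to a naphthol may compete with the slower cleavage of the aryl acetal. The fallback splits the unmasking into two near-neutral operations. It sets out from 20: TMSOTf/2,2′-bipyridyl (CH2Cl2, 0 °C, then H2O) removes both methoxymethyl groups without free Brønsted acid and gives (3R)-3-(tert-butyldimethylsilyloxy)-8-hydroxy-5-(4-hydroxy-2-oxo-2H-pyran-6-yl)-6-(3-methylbutyl)-3,4-dihydronaphthalen-1(2H)-one F7. HF·pyridine buffered with pyridine (THF, 0 °C) then removes the silyl ether and arrives at 21.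

Further compounds
F1 | step 10 | (3R)-3-(tert-butyldimethylsilyloxy)-4-{5-(methoxymethoxy)-2-[4-(methoxymethoxy)-2-oxo-2H-pyran-6-yl]-3-(3-methylbutyl)phenyl}butanoic acid | CC(C)CCc1cc(OCOC)cc(C[C@@H](O[Si](C)(C)C(C)(C)C)CC(=O)O)c1-c1cc(OCOC)cc(=O)o1
F2 | step 10 | (3R)-3-(tert-butyldimethylsilyloxy)-4-{5-(methoxymethoxy)-2-[4-(methoxymethoxy)-2-oxo-2H-pyran-6-yl]-3-(3-methylbutyl)phenyl}butanoyl chloride | CC(C)CCc1cc(OCOC)cc(C[C@@H](O[Si](C)(C)C(C)(C)C)CC(=O)Cl)c1-c1cc(OCOC)cc(=O)o1
F3 | step 8 | 2-[(2R)-2-(tert-butyldimethylsilyloxy)-3-chloropropyl]-4-(methoxymethoxy)-6-(3-methylbutyl)benzoic acid | CC(C)CCc1cc(OCOC)cc(C[C@@H](O[Si](C)(C)C(C)(C)C)CCl)c1C(=O)O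
F4 | step 8 | 2-[(2R)-2-(tert-butyldimethylsilyloxy)-3-chloropropyl]-4-(methoxymethoxy)-6-(3-methylbutyl)benzoyl chloride | CC(C)CCc1cc(OCOC)cc(C[C@@H](O[Si](C)(C)C(C)(C)C)CCl)c1C(=O)Cl
F5 | step 8 | 6-(2-{2-[(2R)-2-(tert-butyldimethylsilyloxy)-3-chloropropyl]-4-(methoxymethoxy)-6-(3-methylbutyl)phenyl}-2-oxoethyl)-2,2-dimethyl-4H-1,3-dioxin-4-one | CC(C)CCc1cc(OCOC)cc(C[C@@H](O[Si](C)(C)C(C)(C)C)CCl)c1C(=O)CC1=CC(=O)OC(C)(C)O1
F6 | step 8 | 6-{2-[(2R)-2-(tert-butyldimethylsilyloxy)-3-chloropropyl]-4-(methoxymethoxy)-6-(3-methylbutyl)phenyl}-4-hydroxy-2H-pyran-2-one | CC(C)CCc1cc(OCOC)cc(C[C@@H](O[Si](C)(C)C(C)(C)C)CCl)c1-c1cc(O)cc(=O)o1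
F7 | step 11 | (3R)-3-(tert-butyldimethylsilyloxy)-8-hydroxy-5-(4-hydroxy-2-oxo-2H-pyran-6-yl)-6-(3-methylbutyl)-3,4-dihydronaphthalen-1(2H)-one | CC(C)CCc1cc(O)c2c(c1-c1cc(O)cc(=O)o1)C[C@@H](O[Si](C)(C)C(C)(C)C)CC2=O
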